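**Retrosynthetic overview**
- The last step frees the C6 phenol of the benzofuran from a MOM ether; before that the molecule is cut at the pentenyl chain.
- Feature: the stereocentre C4 and its methyl C5 of the pent-2-en-2-yl chain are a two-carbon unit held between chromene C6 and the alkene carbon C3. This unit is ethylene, so the C6–C4 and C4–C3 bonds are both cut, giving a chromen-6-ylboronic acid, ethylene and the E enol triflate TfO–CH=C(CH3)–benzofuranyl (palladium three-component 1,1-arylalkenylation, stereocentre set by a chiral ligand).
- Triflate: 2,4-dihydroxyacetophenone (benzene ring C) is iodinated at C5; Sonogashira/5-endo-dig annulation with 2-methylbut-3-yn-1-ol closes furan ring D and brings in the side chain at the alcohol oxidation level; MOM protection, oxidation and E-enolate triflation follow.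
- Boronic acid: 4-bromo-3-methoxyphenol (benzene ring A) is converted to its dimethylpropargyl ether, and Claisen/oxa-6π cyclisation closes pyran ring B with bromine already at C6, because electrophilic bromination of the finished chromene would attack its electron-rich C3=C4 bond; Br/Li exchange and borylation follow.
- Ring order: ring B and ring D are each closed on their own fragment before the union; the key step closes no ring.

Key step: step 9

Assumption: racemic 2-methylbut-3-yn-1-ol is taken as a catalogue compound.
Assumption: the sense of induction of the chiral ligand in the key step cannot be predicted; the route is written for the enantiomer of 4-tert-butyl-2-[5-(trifluoromethyl)pyridin-2-yl]-4,5-dihydro-1,3-oxazole ("PyrOx ligand") that delivers the S centre.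

**Route**

Step 1
Reactants: 1 4-bromo-3-methoxyphenol; 2 3-chloro-3-methylbut-1-yne
Product: 3 1-bromo-2-methoxy-4-[(2-methylbut-3-yn-2-yl)oxy]benzene
Conditions: DBU, CuCl2·2H2O (cat.), MeCN, 0 °C → rt
Reagents that add atoms: none
Why: Copper-catalysed propargylic etherification of the phenol with the tertiary propargyl chloride is the standard entry to aryl 1,1-dimethylpropargyl ethers and leaves the aryl bromide untouched.

Step 2
Reactants: 3 1-bromo-2-methoxy-4-[(2-methylbut-3-yn-2-yl)oxy]benzene
Product: 5 6-bromo-7-methoxy-2,2-dimethyl-2H-chromene, via ortho-allenylphenol 4 (not isolated)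
Conditions: N,N-diethylaniline, 170 °C
Reagents that add atoms: none
Why: Aromatic propargyl Claisen rearrangement to the less hindered ortho position (para to OMe, away from the site flanked by OMe) gives allenylphenol 4, whose 1,5-hydrogen shift and oxa-6π electrocyclisation close pyran ring B with the bromine already fixed at C6.

Step 3
Reactants: 5 6-bromo-7-methoxy-2,2-dimethyl-2H-chromene
Product: 8 (7-methoxy-2,2-dimethyl-2H-chromen-6-yl)boronic acid, via aryllithium 6 (not isolated), via lithium triisopropoxyborate 7 (not isolated)
Conditions: n-BuLi, THF, −78 °C; B(OiPr)3, −78 °C → rt; 1 M HCl, 0 °C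
Reagents that add atoms: triisopropyl borate, CC(C)OB(OC(C)C)OC(C)C; water, O
Why: Bromine–lithium exchange at −78 °C is faster than any reaction of n-BuLi with the chromene, and borate trapping followed by brief mild hydrolysis is the standard arylboronic acid synthesis.

Step 4
Reactants: 9 1-(2,4-dihydroxyphenyl)ethan-1-one (2,4-dihydroxyacetophenone)
Product: 10 1-(2,4-dihydroxy-5-iodophenyl)ethan-1-one
Conditions: ICl (1.0 equiv), AcOH, rt
Reagents that add atoms: iodine monochloride, ClI
Why: Electrophilic aromatic iodination of the resorcinol ring should go to C5, ortho to the free 4-OH and para to the chelated 2-OH, the less hindered of the two doubly activated positions.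

Step 5
Reactants: 10 1-(2,4-dihydroxy-5-iodophenyl)ethan-1-one; 11 2-methylbut-3-yn-1-ol (racemic)
Product: 13 1-[6-hydroxy-2-(1-hydroxypropan-2-yl)-1-benzofuran-5-yl]ethan-1-one (racemic), via ortho-alkynylphenol 12 (not isolated)
Conditions: Pd(PPh3)2Cl2 (3 mol%), CuI (5 mol%), Et3N, DMF, 60 °C
Reagents that add atoms: none
Why: Sonogashira coupling at the C–I bond gives ortho-alkynylphenol 12, whose 4-OH adds 5-endo-dig to the metal-activated alkyne to close furan ring D (coupling–cycloisomerisation of ortho-iodophenols), while the chelated 2-OH and the aliphatic OH stay out.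

Step 6
Reactants: 13 1-[6-hydroxy-2-(1-hydroxypropan-2-yl)-1-benzofuran-5-yl]ethan-1-one
Product: 14 1-[2-(1-hydroxypropan-2-yl)-6-(methoxymethoxy)-1-benzofuran-5-yl]ethan-1-one (racemic)
Conditions: NaH (1.0 equiv), DMF, 0 °C; MOMCl (1.05 equiv), 0 °C → rt
Reagents that add atoms: chloromethyl methyl ether, COCCl
Why: One equivalent of NaH deprotonates only the far more acidic phenol, and the phenoxide is O-alkylated by MOMCl (Williamson-type etherification) while the neutral primary alcohol stays free.

Step 7
Reactants: 14 1-[2-(1-hydroxypropan-2-yl)-6-(methoxymethoxy)-1-benzofuran-5-yl]ethan-1-one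
Product: 15 2-[5-acetyl-6-(methoxymethoxy)-1-benzofuran-2-yl]propanal (racemic)
Conditions: Dess–Martin periodinane, CH2Cl2, 0 °C → rt; used crude
Reagents that add atoms: none
Why: Dess–Martin oxidation takes the primary alcohol to the aldehyde under conditions that spare the MOM ether, the ketone and the benzofuran, and the racemic centre is erased in the next step.

Step 8
Reactants: 15 2-[5-acetyl-6-(methoxymethoxy)-1-benzofuran-2-yl]propanal
Product: 17 (1E)-2-[5-acetyl-6-(methoxymethoxy)-1-benzofuran-2-yl]prop-1-en-1-yl trifluoromethanesulfonate, via potassium enolate 16 (not isolated)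
Conditions: KOtBu (1.05 equiv), THF, −78 °C; PhNTf2, −78 → 0 °C; chromatography
Reagents that add atoms: N-phenylbis(trifluoromethanesulfonimide), O=S(=O)(N(c1ccccc1)S(=O)(=O)C(F)(F)F)C(F)(F)F
Why: KOtBu removes only the doubly activated α-hydrogen (aldehyde and benzofuranyl) and not a ketone methyl hydrogen, and O-sulfonylation of the conjugated enolate with PhNTf2 should favour the E triflate, in which oxygen lies cis to methyl and the benzofuran stays coplanar; the minor Z isomer is removed by chromatography.

Step 9
Reactants: 17 (1E)-2-[5-acetyl-6-(methoxymethoxy)-1-benzofuran-2-yl]prop-1-en-1-yl trifluoromethanesulfonate; 18 ethylene; 8 (7-methoxy-2,2-dimethyl-2H-chromen-6-yl)boronic acid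
Product: 19 1-{6-(methoxymethoxy)-2-[(2E,4S)-4-(7-methoxy-2,2-dimethyl-2H-chromen-6-yl)pent-2-en-2-yl]-1-benzofuran-5-yl}ethan-1-one
Conditions: Pd2(dba)3 (3 mol%), PyrOx ligand (9 mol%; antipode chosen for the 4S product), NaHCO3 (2 equiv), ethylene (1 atm), DMA, 55 °C
Reagents that add atoms: none
Why: Proposed new method: zerovalent palladium adds oxidatively to the C–OTf bond of 17 to give a cationic alkenyl divalent palladium that inserts ethylene; β-hydride elimination and reinsertion of the palladium hydride with reversed regiochemistry turn the homoallyl complex into the allyl complex CH3–CH–CH–C(CH3)(benzofuranyl), which transmetalates with 8 and reductively eliminates at the methyl-bearing terminus, so the C3–C4 bond and the bond from C4 to chromene C6 form and no ring closes. The closest known reaction is the racemic palladium-catalysed 1,1-arylvinylation of ethylene with alkenyl triflates and arylboronic acids, run without added ligand; the new element is a chiral pyridine-oxazoline ligand of the kind that controls enantioselective redox-relay Heck reactions of alkenyl triflates on cationic palladium. The C4 stereocentre is set by this ligand, which must hold palladium on one face of the allyl fragment (at hydride return to the bound diene, or through faster reductive elimination of one of two equilibrating diastereomeric allyl(aryl)palladium complexes) so that the aryl group is delivered to that face. The step needs 1,1- over 1,3-selectivity, secured because the other allyl terminus is fully substituted and its arylation would break conjugation with the benzofuran; retention of the E geometry, secured because syn/anti exchange at that terminus requires palladium σ-bound to a tertiary carbon and the benzofuranyl-syn arrangement is in any case the more stable one; and chemoselectivity for ethylene over the hindered chromene C3=C4 bond and over direct Suzuki coupling, secured by excess ethylene and the slow transmetalation under weak-base, phosphine-free conditions. Ligand is used in excess over palladium so that unligated palladium does not run a racemic background reaction.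

Step 10
Reactants: 19 1-{6-(methoxymethoxy)-2-[(2E,4S)-4-(7-methoxy-2,2-dimethyl-2H-chromen-6-yl)pent-2-en-2-yl]-1-benzofuran-5-yl}ethan-1-one
Product: 20 1-{6-hydroxy-2-[(2E,4S)-4-(7-methoxy-2,2-dimethyl-2H-chromen-6-yl)pent-2-en-2-yl]-1-benzofuran-5-yl}ethan-1-one
Conditions: HCl (1.25 M in MeOH), THF, 0 °C → rt
Reagents that add atoms: none
Why: Acid-catalysed acetal cleavage (transacetalisation to methanol) of a MOM ether ortho to a carbonyl group is unusually fast because the freed phenol is chelated, so conditions mild enough to spare the chromene, the trisubstituted alkene and the C4 stereocentre should suffice.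

**Compound list**
1 | 4-bromo-3-methoxyphenol | COc1cc(O)ccc1Br | starting material
2 | 3-chloro-3-methylbut-1-yne | CC(C)(Cl)C#C | starting material
3 | 1-bromo-2-methoxy-4-[(2-methylbut-3-yn-2-yl)oxy]benzene | COc1cc(OC(C)(C)C#C)ccc1Br | intermediate
4 | 4-bromo-5-methoxy-2-(3-methylbuta-1,2-dien-1-yl)phenol | COc1cc(O)c(C=C=C(C)C)cc1Br | intermediate (not isolated)
5 | 6-bromo-7-methoxy-2,2-dimethyl-2H-chromene | COc1cc2OC(C)(C)C=Cc2cc1Br | intermediate
6 | (7-methoxy-2,2-dimethyl-2H-chromen-6-yl)lithium | [Li]c1cc2C=CC(C)(C)Oc2cc1OC | intermediate (not isolated)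
7 | lithium triisopropoxy(7-methoxy-2,2-dimethyl-2H-chromen-6-yl)borate | [Li+].COc1cc2OC(C)(C)C=Cc2cc1[B-](OC(C)C)(OC(C)C)OC(C)C | intermediate (not isolated)
8 | (7-methoxy-2,2-dimethyl-2H-chromen-6-yl)boronic acid | COc1cc2c(cc1B(O)O)C=CC(C)(C)O2 | intermediate
9 | 1-(2,4-dihydroxyphenyl)ethan-1-one | CC(=O)c1ccc(O)cc1O | starting material
10 | 1-(2,4-dihydroxy-5-iodophenyl)ethan-1-one | CC(=O)c1cc(I)c(O)cc1O | intermediate
11 | 2-methylbut-3-yn-1-ol (racemic) | C#CC(C)CO | starting material
12 | 1-[2,4-dihydroxy-5-(4-hydroxy-3-methylbut-1-yn-1-yl)phenyl]ethan-1-one | CC(=O)c1cc(C#CC(C)CO)c(O)cc1O | intermediate (not isolated)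
13 | 1-[6-hydroxy-2-(1-hydroxypropan-2-yl)-1-benzofuran-5-yl]ethan-1-one (racemic) | CC(=O)c1cc2cc(C(C)CO)oc2cc1O | intermediate
14 | 1-[2-(1-hydroxypropan-2-yl)-6-(methoxymethoxy)-1-benzofuran-5-yl]ethan-1-one (racemic) | CC(=O)c1cc2cc(C(C)CO)oc2cc1OCOC | intermediate
15 | 2-[5-acetyl-6-(methoxymethoxy)-1-benzofuran-2-yl]propanal (racemic) | CC(=O)c1cc2cc(C(C)C=O)oc2cc1OCOC | intermediate
16 | potassium (1E)-2-[5-acetyl-6-(methoxymethoxy)-1-benzofuran-2-yl]prop-1-en-1-olate | [K+].[O-]/C=C(\C)c1cc2cc(C(C)=O)c(OCOC)cc2o1 | intermediate (not isolated)
17 | (1E)-2-[5-acetyl-6-(methoxymethoxy)-1-benzofuran-2-yl]prop-1-en-1-yl trifluoromethanesulfonate | FC(F)(F)S(=O)(=O)O/C=C(\C)c1cc2cc(C(C)=O)c(OCOC)cc2o1 | intermediate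
18 | ethylene | C=C | starting material
19 | 1-{6-(methoxymethoxy)-2-[(2E,4S)-4-(7-methoxy-2,2-dimethyl-2H-chromen-6-yl)pent-2-en-2-yl]-1-benzofuran-5-yl}ethan-1-one | COc1cc2c(cc1[C@@H](C)/C=C(\C)c1cc3cc(C(C)=O)c(OCOC)cc3o1)C=CC(C)(C)O2 | intermediate
20 | 1-{6-hydroxy-2-[(2E,4S)-4-(7-methoxy-2,2-dimethyl-2H-chromen-6-yl)pent-2-en-2-yl]-1-benzofuran-5-yl}ethan-1-one | COc1cc2c(cc1[C@@H](C)/C=C(\C)c1cc3cc(C(C)=O)c(O)cc3o1)C=CC(C)(C)O2 | target

**Step count**
Total steps: 10. Longest linear sequence: 7 (steps 4 to 10); the boronic acid branch (steps 1 to 3) joins at step 9.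

**Steps most likely to fail**

Step 9 (proposed new method). Facial discrimination at the allyl stage may be poor, or a ligand-free racemic pathway may run beside the ligated one. The ligand may also slow ethylene insertion enough that direct Suzuki coupling or release of the diene takes over. Fallback by known chemistry, which separates the vinylation from the asymmetric C–aryl bond formation: the fallback sets out from 17. Suzuki–Miyaura vinylation with potassium vinyltrifluoroborate (Pd(dppf)Cl2, Cs2CO3, THF/H2O, 60 °C) should give, with retention of geometry, 1-{6-(methoxymethoxy)-2-[(2E)-penta-2,4-dien-2-yl]-1-benzofuran-5-yl}ethan-1-one F1. Nickel-catalysed enantioselective Markovnikov 1,2-hydroarylation of this terminal 1,3-diene with boronic acid 8 (Ni(cod)2, chiral spiro aminophosphine ligand, MeOH) should then place hydrogen on the terminal carbon and the aryl group on C4, and the fallback comes back to the route at 19.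

Step 8. Trapping of the enolate may discriminate poorly between the two geometries, and the E and Z triflates may be hard to separate. Whether a Z-contaminated triflate would converge on the E product through syn/anti exchange in the allyl intermediate of step 9 is open and is not relied upon. Fallback through a purifiable, stereodefined enol silane: the fallback sets out from 15. Soft enolisation and silylation (TBSCl, DBU, CH2Cl2, rt), which leaves the methyl ketone alone, followed by chromatography on Et3N-deactivated silica, should give 1-{2-[(1E)-1-{[tert-butyl(dimethyl)silyl]oxy}prop-1-en-2-yl]-6-(methoxymethoxy)-1-benzofuran-5-yl}ethan-1-one F2; the Z isomer is hydrolysed back to 15 and recycled. Fluoride-triggered exchange of silicon for the triflyl group with in situ trapping (CsF, PhNTf2, DME, rt) should keep the geometry, and the fallback comes back to the route at 17.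

Step 10. The acid may hydrate or dimerise the chromene C3=C4 bond, or protonate the trisubstituted alkene to a benzofuranyl-stabilised cation with geometric scrambling or double-bond migration. Fallback by changing the order of events, so that acid never meets the chromene or the stereocentre: the fallback sets out from 17. The same methanolic HCl treatment, applied to the acid-stable enol triflate, should give (1E)-2-(5-acetyl-6-hydroxy-1-benzofuran-2-yl)prop-1-en-1-yl trifluoromethanesulfonate F3. This compound is then coupled with ethylene 18 and boronic acid 8 under the conditions of step 9, where the chelated, weakly acidic phenol should be tolerated by NaHCO3, and the fallback comes back to the route at 20.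

**Further compounds**
F1 | step 9 | 1-{6-(methoxymethoxy)-2-[(2E)-penta-2,4-dien-2-yl]-1-benzofuran-5-yl}ethan-1-one | C=C/C=C(\C)c1cc2cc(C(C)=O)c(OCOC)cc2o1
F2 | step 8 | 1-{2-[(1E)-1-{[tert-butyl(dimethyl)silyl]oxy}prop-1-en-2-yl]-6-(methoxymethoxy)-1-benzofuran-5-yl}ethan-1-one | CC(=O)c1cc2cc(/C(C)=C/O[Si](C)(C)C(C)(C)C)oc2cc1OCOC
F3 | step 10 | (1E)-2-(5-acetyl-6-hydroxy-1-benzofuran-2-yl)prop-1-en-1-yl trifluoromethanesulfonate | FC(F)(F)S(=O)(=O)O/C=C(\C)c1cc2cc(C(C)=O)c(O)cc2o1
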